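**Retrosynthetic overview**

1. The quinone is unveiled last, by oxidative demethylation of a 1,4-dimethoxyarene with (NH4)2Ce(NO3)6; both quinone oxygens come from water.
2. The two β,γ-unsaturated ketone arms come from two α-selective allylbarium additions (the aryl-bearing C5 unit to a lactone carbonyl, prenyl to a neopentyl aldehyde), each followed by Dess–Martin oxidation.
3. Key disconnection: the ring C–O bond of a bicyclic δ-lactone, made by a catalytic enantioselective Baeyer–Villiger desymmetrisation of meso cis-1,5-dimethylbicyclo[3.3.0]octan-3-one. One oxygen insertion opens ring A at the right C–C bond, gives the two quaternary carbons arms of different length and fixes both configurations.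
4. The meso ketone comes from mono-deoxygenation of commercial cis-1,5-dimethylbicyclo[3.3.0]octane-3,7-dione, which already holds the cis-vicinal quaternary methyl carbons.
5. Rings: none is built. Ring B of the dione is carried through as the cyclopentane, ring A is opened, and the quinone ring comes from 4-methoxy-2-methylphenol (C5 chain by SN2′ opening of isoprene monoxide).

Assumption: the sense of induction in step 3 cannot be predicted, so the ligand antipode that gives the (4aR,7aR)-lactone is chosen after a screen (both antipodes are accessible from (S)- or (R)-pipecolic acid).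

**Route**

Step 1
Reactants: 1 cis-1,5-dimethylbicyclo[3.3.0]octane-3,7-dione; 2 2,2-dimethylpropane-1,3-diol
Product: 3 cis-1,5-dimethylbicyclo[3.3.0]octane-3,7-dione mono(2,2-dimethylpropane-1,3-diyl) ketal
Conditions: 2 (1.0 equiv), p-TsOH·H2O (5 mol%), toluene, reflux, Dean–Stark trap
Reagents that add atoms: none
Why: Acid-catalysed ketalisation with one equivalent of diol gives the mono-ketal statistically (recovered 1 and bis-ketal are recycled), and 3 keeps the mirror plane, so no stereocentre is at stake.

Step 2
Reactants: 3 mono-ketal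
Product: 6 cis-1,5-dimethylbicyclo[3.3.0]octan-3-one (meso), via hydrazone 4 (not isolated), via deoxygenated ketal 5 (not isolated)
Conditions: N2H4·H2O, KOH, diethylene glycol, 130 °C then 200 °C; then 2 M HCl, THF, 50 °C
Reagents that add atoms: water, O
Why: Wolff–Kishner reduction (Huang-Minlon variant) removes the free carbonyl of ring B under base, to which the ketal is inert, and the acidic work-up hydrolyses the ketal to the ring A ketone; the cis fusion cannot epimerise because both fusion carbons are quaternary.

Step 3
Reactants: 6 cis-1,5-dimethylbicyclo[3.3.0]octan-3-one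
Product: 7 (4aR,7aR)-4a,7a-dimethylhexahydrocyclopenta[c]pyran-3(1H)-one
Conditions: Sc(OTf)3 (10 mol%), C2-symmetric chiral N,N′-dioxide ligand from pipecolic acid 2,6-diisopropylanilide (12 mol%), m-CPBA (1.5 equiv), EtOAc, −20 °C
Reagents that add atoms: m-chloroperbenzoic acid, OOC(=O)c1cccc(Cl)c1
Why: Proposed new method: the chiral Sc(OTf)3–N,N′-dioxide complex (trivalent scandium) binds ketone and peracid together, the peracid adds from the convex face to give a Criegee adduct, and the ligand pocket allows only the rotamer in which the O–O bond is antiperiplanar to one of the two enantiotopic CH2–C(=O) bonds, so that this bond alone migrates with retention; one oxygen insertion thus opens ring A, gives the quaternary carbons a CH2–O arm and a CH2–C(=O) arm and fixes both as R, while the uncatalysed peracid oxidation of a cyclopentanone is slow at −20 °C and keeps the racemic background small; closest known reaction type: Lewis acid/N,N′-dioxide-catalysed desymmetrising Baeyer–Villiger oxidation of 3-substituted cyclobutanones and 4-substituted cyclohexanones, not yet shown for a meso cyclopentanone.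

Step 4
Reactants: 8 4-methoxy-2-methylphenol
Product: 10 1-bromo-2,5-dimethoxy-3-methylbenzene, via bromophenol 9 (not isolated)
Conditions: NBS (1.05 equiv), MeCN, 0 °C; then K2CO3, MeI, 50 °C
Reagents that add atoms: N-bromosuccinimide, O=C1CCC(=O)N1Br; iodomethane, CI
Why: Electrophilic aromatic bromination goes ortho to the free hydroxyl (para is blocked by OMe), and Williamson O-methylation of the crude bromophenol in the same flask gives the hydroquinone dimethyl ether.

Step 5
Reactants: 10 1-bromo-2,5-dimethoxy-3-methylbenzene; 11 2-methyl-2-vinyloxirane (isoprene monoxide)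
Product: 13 (E)-4-(2,5-dimethoxy-3-methylphenyl)-2-methylbut-2-en-1-ol, via aryl Grignard reagent 12 (not isolated)
Conditions: Mg, THF, reflux; then CuI (10 mol%), 11, THF, −30 °C to 0 °C
Reagents that add atoms: none
Why: Copper-catalysed SN2′ opening of the vinyl epoxide by the aryl Grignard reagent puts the aryl group on the vinyl terminus and gives the (E)-trisubstituted allylic alcohol as the major isomer (about 9:1 expected; the minor Z and SN2 products are removed by chromatography).

Step 6
Reactants: 13 (E)-4-(2,5-dimethoxy-3-methylphenyl)-2-methylbut-2-en-1-ol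
Product: 15 1-[(E)-4-chloro-3-methylbut-2-en-1-yl]-2,5-dimethoxy-3-methylbenzene, via allylic mesylate 14 (not isolated)
Conditions: MsCl, s-collidine, LiCl, DMF, 0 °C
Reagents that add atoms: lithium chloride, [Li+].[Cl-]
Why: Mesylation followed by in situ SN2 displacement by chloride at the primary allylic carbon gives the chloride without allylic transposition or loss of E geometry.

Step 7
Reactants: 15 allylic chloride; 7 (4aR,7aR)-lactone
Product: 17 (E)-6-(2,5-dimethoxy-3-methylphenyl)-1-[(1R,2R)-2-(hydroxymethyl)-1,2-dimethylcyclopentyl]-4-methylhex-4-en-2-one, via allylbarium chloride 16 (not isolated)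
Conditions: BaI2, Li, biphenyl, THF, rt; 15 (1.2 equiv), −78 °C; then 7, −78 °C; pH 7 buffer
Reagents that add atoms: none
Why: Activated barium inserts into the allylic chloride to give an allylbarium reagent that keeps its E geometry at −78 °C and attacks carbonyl groups through its unsubstituted α-carbon (α-selective allylbarium addition); the barium lactolate of the δ-lactone does not collapse at −78 °C, so one allyl group adds and the β,γ-unsaturated ketone (in equilibrium with its cyclic hemiketal) appears only on work-up.

Step 8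
Reactants: 17 hydroxy ketone
Product: 18 (1R,2R)-2-[(E)-6-(2,5-dimethoxy-3-methylphenyl)-4-methyl-2-oxohex-4-en-1-yl]-1,2-dimethylcyclopentane-1-carbaldehyde
Conditions: Dess–Martin periodinane, pyridine, CH2Cl2, 0 °C to rt
Reagents that add atoms: none
Why: Dess–Martin oxidation of the neopentyl primary alcohol goes through the open hydroxy-ketone tautomer under buffered, near-neutral conditions that do not move the β,γ double bond into conjugation.

Step 9
Reactants: 18 keto aldehyde; 19 1-chloro-3-methylbut-2-ene (prenyl chloride)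
Product: 21 (E)-6-(2,5-dimethoxy-3-methylphenyl)-1-[(1R,2R)-2-(1-hydroxy-4-methylpent-3-en-1-yl)-1,2-dimethylcyclopentyl]-4-methylhex-4-en-2-one, via prenylbarium chloride 20 (not isolated)
Conditions: BaI2, Li, biphenyl, THF, rt; 19, −78 °C; then 20 (1.05 equiv) added to 18, THF, −90 °C; pH 7 buffer
Reagents that add atoms: none
Why: Prenylbarium chloride adds through its primary α-carbon to give the linear prenyl carbinol (α-selective allylbarium addition), and at −90 °C with a limiting amount of reagent the aldehyde should react well ahead of the flanked dialkyl ketone; the new carbinol centre forms as a mixture of epimers that is erased in step 10.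

Step 10
Reactants: 21 hydroxy ketone
Product: 22 (E)-6-(2,5-dimethoxy-3-methylphenyl)-1-[(1R,2R)-1,2-dimethyl-2-(4-methylpent-3-enoyl)cyclopentyl]-4-methylhex-4-en-2-one
Conditions: Dess–Martin periodinane, pyridine, CH2Cl2, 0 °C to rt
Reagents that add atoms: none
Why: Dess–Martin oxidation of the hindered homoallylic secondary alcohol gives the prenyl ketone without isomerising either β,γ-unsaturated ketone.

Step 11
Reactants: 22 dimethoxyarene diketone
Product: 23 2-[(E)-6-[(1R,2R)-1,2-dimethyl-2-(4-methylpent-3-enoyl)cyclopentyl]-3-methyl-5-oxohex-2-en-1-yl]-6-methylcyclohexa-2,5-diene-1,4-dione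
Conditions: (NH4)2Ce(NO3)6 (2.5 equiv), MeCN/H2O (2:1), 0 °C
Reagents that add atoms: water, O
Why: Oxidative demethylation of the 1,4-dimethoxyarene by the tetravalent cerium salt (arene radical cation, attack of water at the two ipso carbons, loss of methanol) gives the p-benzoquinone and leaves the ketones and the isolated trisubstituted alkenes untouched.

**Compound list**

1 | cis-1,5-dimethylbicyclo[3.3.0]octane-3,7-dione (meso) | O=C1C[C@@]2(C)CC(=O)C[C@@]2(C)C1 | starting material
2 | 2,2-dimethylpropane-1,3-diol | OCC(C)(C)CO | starting material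
3 | cis-1,5-dimethylbicyclo[3.3.0]octane-3,7-dione mono(2,2-dimethylpropane-1,3-diyl) ketal (achiral) | O=C1C[C@@]2(C)CC3(OCC(C)(C)CO3)C[C@@]2(C)C1 | intermediate
4 | hydrazone of 3 at the free carbonyl | NN=C1C[C@@]2(C)CC3(OCC(C)(C)CO3)C[C@@]2(C)C1 | intermediate
5 | cis-1,5-dimethylbicyclo[3.3.0]octan-3-one 2,2-dimethylpropane-1,3-diyl ketal | C1C[C@@]2(C)CC3(OCC(C)(C)CO3)C[C@@]2(C)C1 | intermediate
6 | cis-1,5-dimethylbicyclo[3.3.0]octan-3-one (meso; (3aR,6aS)-3a,6a-dimethylhexahydropentalen-2(1H)-one) | O=C1C[C@@]2(C)CCC[C@@]2(C)C1 | intermediate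
7 | (4aR,7aR)-4a,7a-dimethylhexahydrocyclopenta[c]pyran-3(1H)-one | O=C1C[C@@]2(C)CCC[C@@]2(C)CO1 | intermediate
8 | 4-methoxy-2-methylphenol | COc1ccc(O)c(C)c1 | starting material
9 | 2-bromo-4-methoxy-6-methylphenol | COc1cc(C)c(O)c(Br)c1 | intermediate
10 | 1-bromo-2,5-dimethoxy-3-methylbenzene | COc1cc(C)c(OC)c(Br)c1 | intermediate
11 | 2-methyl-2-vinyloxirane (racemic) | CC1(C=C)CO1 | starting material
12 | (2,5-dimethoxy-3-methylphenyl)magnesium bromide | COc1cc(C)c(OC)c([Mg]Br)c1 | intermediate
13 | (E)-4-(2,5-dimethoxy-3-methylphenyl)-2-methylbut-2-en-1-ol | OC/C(C)=C/Cc1cc(OC)cc(C)c1OC | intermediate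
14 | (E)-4-(2,5-dimethoxy-3-methylphenyl)-2-methylbut-2-en-1-yl methanesulfonate | CS(=O)(=O)OC/C(C)=C/Cc1cc(OC)cc(C)c1OC | intermediate
15 | 1-[(E)-4-chloro-3-methylbut-2-en-1-yl]-2,5-dimethoxy-3-methylbenzene | ClC/C(C)=C/Cc1cc(OC)cc(C)c1OC | intermediate
16 | [(E)-4-(2,5-dimethoxy-3-methylphenyl)-2-methylbut-2-en-1-yl]barium chloride | Cl[Ba]C/C(C)=C/Cc1cc(OC)cc(C)c1OC | intermediate
17 | (E)-6-(2,5-dimethoxy-3-methylphenyl)-1-[(1R,2R)-2-(hydroxymethyl)-1,2-dimethylcyclopentyl]-4-methylhex-4-en-2-one (in equilibrium with its cyclic hemiketal) | OC[C@]1(C)CCC[C@]1(C)CC(=O)C/C(C)=C/Cc1cc(OC)cc(C)c1OC | intermediate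
18 | (1R,2R)-2-[(E)-6-(2,5-dimethoxy-3-methylphenyl)-4-methyl-2-oxohex-4-en-1-yl]-1,2-dimethylcyclopentane-1-carbaldehyde | O=C[C@]1(C)CCC[C@]1(C)CC(=O)C/C(C)=C/Cc1cc(OC)cc(C)c1OC | intermediate
19 | 1-chloro-3-methylbut-2-ene | CC(C)=CCCl | starting material
20 | (3-methylbut-2-en-1-yl)barium chloride | CC(C)=CC[Ba]Cl | intermediate
21 | (E)-6-(2,5-dimethoxy-3-methylphenyl)-1-[(1R,2R)-2-(1-hydroxy-4-methylpent-3-en-1-yl)-1,2-dimethylcyclopentyl]-4-methylhex-4-en-2-one (both carbinol epimers) | CC(C)=CCC(O)[C@]1(C)CCC[C@]1(C)CC(=O)C/C(C)=C/Cc1cc(OC)cc(C)c1OC | intermediate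
22 | (E)-6-(2,5-dimethoxy-3-methylphenyl)-1-[(1R,2R)-1,2-dimethyl-2-(4-methylpent-3-enoyl)cyclopentyl]-4-methylhex-4-en-2-one | CC(C)=CCC(=O)[C@]1(C)CCC[C@]1(C)CC(=O)C/C(C)=C/Cc1cc(OC)cc(C)c1OC | intermediate
23 | 2-[(E)-6-[(1R,2R)-1,2-dimethyl-2-(4-methylpent-3-enoyl)cyclopentyl]-3-methyl-5-oxohex-2-en-1-yl]-6-methylcyclohexa-2,5-diene-1,4-dione | CC(C)=CCC(=O)[C@]1(C)CCC[C@]1(C)CC(=O)C/C(C)=C/CC1=CC(=O)C=C(C)C1=O | target

**Step count and risks**

Total step count: 11. Longest linear sequence: 8 steps (steps 1, 2, 3, 7, 8, 9, 10, 11 from 1; the arm from 8 through steps 4, 5, 6 and then 7 to 11 is also 8).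

The three steps most likely to fail are 3, 9 and 7.

Step 3 (the proposed new desymmetrisation) may be slow or poorly enantioselective, because cyclopentanones are reluctant Baeyer–Villiger substrates; a modest ee could be raised by recrystallising 7. The fallback uses known chemistry and sets out from 6. Enantioselective deprotonation with the appropriate enantiomer of C2-symmetric lithium bis(1-phenylethyl)amide in the presence of TMSCl (THF, −100 °C) gives the silyl enol ether F1, whose double bond lies toward the future C-7a. Ozonolysis (O3, CH2Cl2/MeOH, −78 °C) with NaBH4 work-up cleaves that double bond and reduces the aldehyde end to give the hydroxy acid F2. F2 lactonises on acidification (cat. p-TsOH, toluene), and the route is rejoined at 7.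

Step 9 may suffer from competing attack on the ketone of 18, or from enolisation of its β,γ-unsaturated ketone followed by intramolecular aldol reaction onto the aldehyde. The fallback changes the order of chain attachment so that no keto aldehyde is made; it sets out from 7. Aminolysis with Me(MeO)NH·HCl and AlMe3 (CH2Cl2, 0 °C to rt) gives the hydroxy Weinreb amide F6, and Dess–Martin oxidation gives the formyl Weinreb amide F7, which has no enolisable position able to reach the aldehyde. Prenylbarium chloride 20 at −78 °C adds to the aldehyde only and gives the prenyl carbinol F8. After deprotonation of the hydroxyl with i-PrMgCl, allylbarium chloride 16 adds once to the Weinreb amide, and the route is rejoined at 21.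

Step 7 may give double addition to the lactone, some attack through the γ-carbon, or proton transfer from the benzylic-allylic CH2 of 16. The fallback reverses the polarity (core as acyl anion, 15 as electrophile) and sets out from 7. Reduction with i-Bu2AlH (CH2Cl2, −78 °C) gives the lactol F3, and propane-1,3-dithiol with BF3·OEt2 gives the hydroxy dithiane F4. Double deprotonation (n-BuLi, 2.2 equiv, THF/HMPA, −30 °C) and SN2 alkylation with chloride 15 at its primary carbon gives the alkylated dithiane F5 with the E alkene intact. Hydrolysis with MeI and CaCO3 in aqueous MeCN releases the ketone, and the route is rejoined at 17.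

**Further compounds**

F1 | step 3 | trimethyl{[(3aS,6aR)-3a,6a-dimethyl-1,3a,4,5,6,6a-hexahydropentalen-2-yl]oxy}silane | C[Si](C)(C)OC1=C[C@]2(C)CCC[C@]2(C)C1
F2 | step 3 | 2-[(1R,2R)-2-(hydroxymethyl)-1,2-dimethylcyclopentyl]acetic acid | OC[C@]1(C)CCC[C@]1(C)CC(=O)O
F3 | step 7 | (4aR,7aR)-4a,7a-dimethyloctahydrocyclopenta[c]pyran-3-ol (both anomers) | OC1C[C@@]2(C)CCC[C@@]2(C)CO1
F4 | step 7 | {(1R,2R)-2-[(1,3-dithian-2-yl)methyl]-1,2-dimethylcyclopentyl}methanol | OC[C@]1(C)CCC[C@]1(C)CC1SCCCS1
F5 | step 7 | {(1R,2R)-2-({2-[(E)-4-(2,5-dimethoxy-3-methylphenyl)-2-methylbut-2-en-1-yl]-1,3-dithian-2-yl}methyl)-1,2-dimethylcyclopentyl}methanol | OC[C@]1(C)CCC[C@]1(C)CC1(C/C(C)=C/Cc2cc(OC)cc(C)c2OC)SCCCS1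
F6 | step 9 | 2-[(1R,2R)-2-(hydroxymethyl)-1,2-dimethylcyclopentyl]-N-methoxy-N-methylacetamide | OC[C@]1(C)CCC[C@]1(C)CC(=O)N(C)OC
F7 | step 9 | 2-[(1R,2R)-2-formyl-1,2-dimethylcyclopentyl]-N-methoxy-N-methylacetamide | O=C[C@]1(C)CCC[C@]1(C)CC(=O)N(C)OC
F8 | step 9 | 2-[(1R,2R)-2-(1-hydroxy-4-methylpent-3-en-1-yl)-1,2-dimethylcyclopentyl]-N-methoxy-N-methylacetamide (both carbinol epimers) | CC(C)=CCC(O)[C@]1(C)CCC[C@]1(C)CC(=O)N(C)OC
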